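**Plan**
Retrosynthesis: cut the pyranone O1–C6 bond (giving a tert-butyl 3-oxo-4-ynoate), then C3–C4 (ester enolate plus enynoyl Weinreb amide), then the bond from C3 to the side-chain methine (Ireland–Claisen), then the methine–vinyl bond (made as the C=C of a cross-metathesis), then the allyl–carbinol bond (Grignard on 3-phenylpropanal).
Enabling feature: in the 2-pyranone ring, O1–C6 with the styryl group on C6, the C2 lactone carbonyl and the C4 hydroxyl are the cycloisomerised form of an ester C=O / ketone / alkyne triad, so O1 and C2–C6 map onto a tert-butyl 3-oxo-4-ynoate.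
Forward: allyl dioxolane from 3-phenylpropanal, cross-metathesis with (S)-1-phenylallyl acetate, Ireland–Claisen, tert-butyl ester, C-acylation with a cinnamaldehyde-derived ynamide, deketalisation, and gold-catalysed closure of the only new ring in the last step.
Stereochemistry: the single stereocentre comes from purchased (S)-1-phenylprop-2-en-1-ol; its C–O chirality is transferred 1,3 to C–C through the chair [3,3] transition state (phenyl equatorial, which also fixes the E-styryl alkene). The second E-styryl unit comes from (E)-cinnamaldehyde.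

Key step: step 12

Assumption: 17 and 18 are handled as mixtures of C2 epimers and keto–enol forms, and the target is written as its open keto tautomer, which may equilibrate with the hemiketal between 4-OH and the side-chain ketone.

Step 1
Reactants: 1 3-phenylpropanal
Product: 2 1-phenylhex-5-en-3-ol (racemic)
Conditions: allylMgBr, Et2O, 0 °C; sat. NH4Cl
Reagents that add atoms: allylmagnesium bromide, C=CC[Mg]Br
Why: Grignard 1,2-addition of the allyl nucleophile to an unhindered aldehyde is fast at 0 °C, and the racemic carbinol centre is removed by the oxidation that follows.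

Step 2
Reactants: 2 1-phenylhex-5-en-3-ol
Product: 3 1-phenylhex-5-en-3-one
Conditions: Dess–Martin periodinane, CH2Cl2, 0 °C → rt
Reagents that add atoms: none
Why: Dess–Martin oxidation runs under near-neutral conditions at or below room temperature, so the β,γ-alkene of the homoallylic ketone should not migrate into conjugation.

Step 3
Reactants: 3 1-phenylhex-5-en-3-one
Product: 4 2-(2-phenylethyl)-2-(prop-2-en-1-yl)-1,3-dioxolane
Conditions: (TMSOCH2)2, TMSOTf (cat.), CH2Cl2, −78 → −20 °C; pyridine quench
Reagents that add atoms: 1,2-bis(trimethylsilyloxy)ethane, C[Si](C)(C)OCCO[Si](C)(C)C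
Why: Noyori ketalisation with the silylated diol is aprotic and cold, so the dioxolane should form without acid-mediated migration of the allyl double bond.

Step 4
Reactants: 5 (1S)-1-phenylprop-2-en-1-ol
Product: 6 (1S)-1-phenylprop-2-en-1-yl acetate
Conditions: Ac2O, Et3N, DMAP (cat.), CH2Cl2, 0 °C
Reagents that add atoms: acetic anhydride, CC(=O)OC(C)=O
Why: DMAP-catalysed O-acylation under basic conditions leaves the C–O bond of the stereocentre untouched, so the S configuration is retained and ionisation of the benzylic allylic system is avoided.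

Step 5
Reactants: 4 2-(2-phenylethyl)-2-(prop-2-en-1-yl)-1,3-dioxolane; 6 (1S)-1-phenylprop-2-en-1-yl acetate (2 equiv)
Product: 7 (1S,2E)-1-phenyl-4-[2-(2-phenylethyl)-1,3-dioxolan-2-yl]but-2-en-1-yl acetate
Conditions: Hoveyda–Grubbs II (5 mol%), 1,4-benzoquinone (10 mol%), CH2Cl2, 40 °C
Reagents that add atoms: none
Why: Olefin cross-metathesis between a fast-dimerising terminal alkene and a slowly dimerising secondary allylic acetate should favour the heterodimer and, because of the branched allylic substituent, the E alkene, while the carbinol stereocentre is not involved.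

Step 6
Reactants: 7 (1S,2E)-1-phenyl-4-[2-(2-phenylethyl)-1,3-dioxolan-2-yl]but-2-en-1-yl acetate
Product: 10 (3R,4E)-5-phenyl-3-{[2-(2-phenylethyl)-1,3-dioxolan-2-yl]methyl}pent-4-enoic acid, via trimethylsilyl ketene acetal 8 (not isolated), via trimethylsilyl ester 9 (not isolated)
Conditions: LDA, TMSCl, THF, −78 °C → rt; H2O, pH 5 buffer
Reagents that add atoms: chlorotrimethylsilane, C[Si](C)(C)Cl (its silyl group is present in 8 and 9 only)
Why: Ireland–Claisen rearrangement, in which kinetic enolisation and in situ O-silylation give 8, whose [3,3] shift through a chair transition state with phenyl equatorial moves the S C–O centre suprafacially into the 3R C–C centre and creates the E-styryl alkene, the silyl ester 9 being hydrolysed on work-up.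

Step 7
Reactants: 10 (3R,4E)-5-phenyl-3-{[2-(2-phenylethyl)-1,3-dioxolan-2-yl]methyl}pent-4-enoic acid
Product: 11 tert-butyl (3R,4E)-5-phenyl-3-{[2-(2-phenylethyl)-1,3-dioxolan-2-yl]methyl}pent-4-enoate
Conditions: tBuOC(=NiPr)NHiPr, CH2Cl2, rt
Reagents that add atoms: O-tert-butyl-N,N'-diisopropylisourea, CC(C)NC(=NC(C)C)OC(C)(C)C
Why: Isourea-mediated tert-butyl esterification (proton transfer from the acid, then tert-butyl transfer to the carboxylate) is neutral, so the dioxolane, both alkenes and the non-enolisable stereocentre should be unaffected.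

Step 8
Reactants: 12 (E)-cinnamaldehyde
Product: 13 [(1E)-4,4-dibromobuta-1,3-dien-1-yl]benzene
Conditions: CBr4, PPh3, CH2Cl2, 0 °C
Reagents that add atoms: carbon tetrabromide, BrC(Br)(Br)Br
Why: Corey–Fuchs (Ramirez) dibromo-olefination is a Wittig-type reaction at the aldehyde that leaves the E-styryl double bond unchanged.

Step 9
Reactants: 13 [(1E)-4,4-dibromobuta-1,3-dien-1-yl]benzene
Product: 15 (4E)-N-methoxy-N-methyl-5-phenylpent-4-en-2-ynamide, via lithium enynyl acetylide 14 (not isolated)
Conditions: n-BuLi (2.1 equiv), THF, −78 °C; then ClC(O)N(OMe)Me, −78 → 0 °C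
Reagents that add atoms: N-methoxy-N-methylcarbamoyl chloride, CON(C)C(=O)Cl; n-butyllithium, [Li]CCCC (lithium present in 14 only)
Why: The second stage of the Corey–Fuchs alkyne synthesis (bromine–lithium exchange, Fritsch–Buttenberg–Wiechell shift, deprotonation) gives acetylide 14, which is C-acylated by the carbamoyl chloride to the Weinreb ynamide without over-addition.

Step 10
Reactants: 11 tert-butyl (3R,4E)-5-phenyl-3-{[2-(2-phenylethyl)-1,3-dioxolan-2-yl]methyl}pent-4-enoate; 15 (4E)-N-methoxy-N-methyl-5-phenylpent-4-en-2-ynamide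
Product: 17 tert-butyl (2RS,6E)-3-oxo-7-phenyl-2-[(1S,2E)-3-phenyl-1-{[2-(2-phenylethyl)-1,3-dioxolan-2-yl]methyl}prop-2-en-1-yl]hept-6-en-4-ynoate, via lithium enolate 16 (not isolated)
Conditions: LDA, THF, −78 °C; then 15, −78 → −40 °C; sat. NH4Cl
Reagents that add atoms: lithium diisopropylamide, [Li]N(C(C)C)C(C)C (lithium present in 16 only)
Why: Claisen-type C-acylation of a lithium ester enolate by a Weinreb amide, in which the N-methoxy chelate holds the tetrahedral adduct until the quench so the ynone never meets enolate, LDA removes only the α-CH2 protons because the ketone is masked, and the new α-centre may be a mixture since it becomes sp2 in step 12.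

Step 11
Reactants: 17 tert-butyl (2RS,6E)-3-oxo-7-phenyl-2-[(1S,2E)-3-phenyl-1-{[2-(2-phenylethyl)-1,3-dioxolan-2-yl]methyl}prop-2-en-1-yl]hept-6-en-4-ynoate
Product: 18 tert-butyl (2RS,6E)-3-oxo-2-[(1E,3S)-5-oxo-1,7-diphenylhept-1-en-3-yl]-7-phenylhept-6-en-4-ynoate
Conditions: pTsOH·H2O (cat.), THF/H2O (4:1), 40 °C
Reagents that add atoms: water, O
Why: Acid-catalysed ketal hydrolysis of a dialkyl-ketone dioxolane with a non-nucleophilic acid should spare the tert-butyl ester and the ynone, and without base no retro-Michael cleavage at the methine can scramble the stereocentre.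

Step 12
Reactants: 18 tert-butyl (2RS,6E)-3-oxo-2-[(1E,3S)-5-oxo-1,7-diphenylhept-1-en-3-yl]-7-phenylhept-6-en-4-ynoate
Product: 19 4-hydroxy-3-[(1E,3S)-5-oxo-1,7-diphenylhept-1-en-3-yl]-6-[(E)-2-phenylethenyl]-2H-pyran-2-one
Conditions: (SPhos)AuNTf2 (5 mol%), MeNO2/AcOH (4:1), rt
Reagents that add atoms: none
Why: Cationic gold(I) π-activates the ynone triple bond, whose distal carbon (future C6, bearing the styryl group) is the electrophilic β-position, and the tert-butyl ester carbonyl oxygen adds to it anti to gold, forming O1–C6 and a 2-tert-butoxypyrylium-type vinylgold species; this oxocarbenium ion sheds isobutene, and protodeauration by AcOH followed by enolisation of the C4 ketone gives the 4-hydroxy-2-pyranone. The closest known reaction type is the gold(I)-catalysed cycloisomerisation of tert-butyl 3-oxoalk-4-ynoates to 4-hydroxy-2-pyranones, used here on a C2-substituted, alkenyl-terminated member of that class. The one ring closes in a 6-endo-dig mode. No stereocentre is created: the C2 epimers converge because that carbon becomes sp2 C3, and the S methine is not enolisable and meets no base, so it should pass through unchanged. The step needs 6-endo O-attack to win over 5-exo attack, over carbocyclisation of the nearby styryl alkene and over participation of the side-chain ketone; ynone polarisation (attack at the α-carbon is electronically disfavoured), the pre-organised 1,3-dicarbonyl geometry and the 7- or 8-membered rings that ketone attack would require should secure this.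

**Compound list**
1 | 3-phenylpropanal | O=CCCc1ccccc1 | starting material
2 | 1-phenylhex-5-en-3-ol (racemic) | C=CCC(O)CCc1ccccc1 | intermediate
3 | 1-phenylhex-5-en-3-one | C=CCC(=O)CCc1ccccc1 | intermediate
4 | 2-(2-phenylethyl)-2-(prop-2-en-1-yl)-1,3-dioxolane | C=CCC1(CCc2ccccc2)OCCO1 | intermediate
5 | (1S)-1-phenylprop-2-en-1-ol | C=C[C@H](O)c1ccccc1 | starting material
6 | (1S)-1-phenylprop-2-en-1-yl acetate | C=C[C@H](OC(C)=O)c1ccccc1 | intermediate
7 | (1S,2E)-1-phenyl-4-[2-(2-phenylethyl)-1,3-dioxolan-2-yl]but-2-en-1-yl acetate | CC(=O)O[C@@H](/C=C/CC1(CCc2ccccc2)OCCO1)c1ccccc1 | intermediate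
8 | O-trimethylsilyl ketene acetal of 7 (formed in the flask) | C=C(O[Si](C)(C)C)O[C@@H](/C=C/CC1(CCc2ccccc2)OCCO1)c1ccccc1 | intermediate
9 | trimethylsilyl (3R,4E)-5-phenyl-3-{[2-(2-phenylethyl)-1,3-dioxolan-2-yl]methyl}pent-4-enoate (formed in the flask) | C(Cc1ccccc1)C2(OCCO2)C[C@@H](/C=C/c3ccccc3)CC(=O)O[Si](C)(C)C | intermediate
10 | (3R,4E)-5-phenyl-3-{[2-(2-phenylethyl)-1,3-dioxolan-2-yl]methyl}pent-4-enoic acid | C(Cc1ccccc1)C2(OCCO2)C[C@@H](/C=C/c3ccccc3)CC(=O)O | intermediate
11 | tert-butyl (3R,4E)-5-phenyl-3-{[2-(2-phenylethyl)-1,3-dioxolan-2-yl]methyl}pent-4-enoate | C(Cc1ccccc1)C2(OCCO2)C[C@@H](/C=C/c3ccccc3)CC(=O)OC(C)(C)C | intermediate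
12 | (E)-cinnamaldehyde | O=C/C=C/c1ccccc1 | starting material
13 | [(1E)-4,4-dibromobuta-1,3-dien-1-yl]benzene | BrC(Br)=C/C=C/c1ccccc1 | intermediate
14 | lithium (3E)-4-phenylbut-3-en-1-yn-1-ide (formed in the flask) | [Li]C#C/C=C/c1ccccc1 | intermediate
15 | (4E)-N-methoxy-N-methyl-5-phenylpent-4-en-2-ynamide | CON(C)C(=O)C#C/C=C/c1ccccc1 | intermediate
16 | lithium enolate of 11 (formed in the flask) | C(Cc1ccccc1)C2(OCCO2)C[C@@H](/C=C/c3ccccc3)C=C(O[Li])OC(C)(C)C | intermediate
17 | tert-butyl (2RS,6E)-3-oxo-7-phenyl-2-[(1S,2E)-3-phenyl-1-{[2-(2-phenylethyl)-1,3-dioxolan-2-yl]methyl}prop-2-en-1-yl]hept-6-en-4-ynoate | C(Cc1ccccc1)C2(OCCO2)C[C@@H](/C=C/c3ccccc3)C(C(=O)OC(C)(C)C)C(=O)C#C/C=C/c4ccccc4 | intermediate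
18 | tert-butyl (2RS,6E)-3-oxo-2-[(1E,3S)-5-oxo-1,7-diphenylhept-1-en-3-yl]-7-phenylhept-6-en-4-ynoate | O=C(CCc1ccccc1)C[C@@H](/C=C/c1ccccc1)C(C(=O)OC(C)(C)C)C(=O)C#C/C=C/c1ccccc1 | intermediate
19 | 4-hydroxy-3-[(1E,3S)-5-oxo-1,7-diphenylhept-1-en-3-yl]-6-[(E)-2-phenylethenyl]-2H-pyran-2-one | O=C(CCc1ccccc1)C[C@@H](/C=C/c1ccccc1)c1c(O)cc(/C=C/c2ccccc2)oc1=O | target

**Step count**
Total: 12 steps. Longest linear sequence: 9 steps (1, 2, 3, 5, 6, 7, 10, 11, 12).

**Steps most likely to fail**

Step 5 (cross-metathesis). The hindered secondary allylic acetate may couple sluggishly while 4 homodimerises, ruthenium hydrides may shift the double bonds, and incomplete E-selectivity would pass through the chair rearrangement as a loss of enantiopurity. The fallback sets out from 4 and comes back at 11, making steps 4–7 unnecessary. Cross-metathesis of 4 with tert-butyl acrylate under the same ruthenium catalyst, a dependable E-selective pairing, should give tert-butyl (2E)-4-[2-(2-phenylethyl)-1,3-dioxolan-2-yl]but-2-enoate F1. Rhodium-catalysed asymmetric 1,4-addition (Hayashi–Miyaura) of (E)-2-phenylethenylboronic acid to F1 with Rh(acac)(C2H4)2/(S)-BINAP in dioxane/H2O should then deliver 11 directly. By the usual model the Rh–alkenyl adds to the αsi face of an (E)-enoate, which corresponds to the 3R ester, so the stereocentre is set by the catalyst instead of by chirality transfer.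

Step 10 (enolate acylation). The β-branched enolate may add slowly, attack the ynamide in a conjugate sense, or add a second time if the tetrahedral adduct collapses early. The fallback sets out from 11 and 13 and comes back at 17. Treatment of 13 with n-BuLi (2 equiv) and then DMF should give (4E)-5-phenylpent-4-en-2-ynal F2. Aldol addition of enolate 16 to this far more electrophilic aldehyde at −78 °C should give tert-butyl (6E)-3-hydroxy-7-phenyl-2-[(1S,2E)-3-phenyl-1-{[2-(2-phenylethyl)-1,3-dioxolan-2-yl]methyl}prop-2-en-1-yl]hept-6-en-4-ynoate F3 as a diastereomer mixture at the two new centres, both of which disappear later. Dess–Martin oxidation of the propargylic alcohol then gives 17.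

Step 12 (gold cycloisomerisation). The gold-activated alkyne may be intercepted by the neighbouring styryl alkene (enyne carbocyclisation), or turnover may stall because the dicarbonyl and the side-chain ketone adopt hemiketal forms or bind the catalyst. The fallback sets out from 17 and comes back at 19 without a π-acid. Conjugate addition of diethylamine to the ynone of 17 (THF, rt) should give tert-butyl (6E)-5-(diethylamino)-3-oxo-7-phenyl-2-[(1S,2E)-3-phenyl-1-{[2-(2-phenylethyl)-1,3-dioxolan-2-yl]methyl}prop-2-en-1-yl]hepta-4,6-dienoate F4. Dilute aqueous H2SO4 in THF should hydrolyse both the enaminone and the dioxolane to tert-butyl (6E)-3,5-dioxo-2-[(1E,3S)-5-oxo-1,7-diphenylhept-1-en-3-yl]-7-phenylhept-6-enoate F5. TFA in CH2Cl2 should then remove the tert-butyl group and close the lactone by attack of the C5 enol oxygen on the carboxyl (classical 3,5-dioxo-ester pyranone closure), giving 19.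

**Further compounds**
F1 | step 5 | tert-butyl (2E)-4-[2-(2-phenylethyl)-1,3-dioxolan-2-yl]but-2-enoate | C(Cc1ccccc1)C2(OCCO2)C/C=C/C(=O)OC(C)(C)C
F2 | step 10 | (4E)-5-phenylpent-4-en-2-ynal | O=CC#C/C=C/c1ccccc1
F3 | step 10 | tert-butyl (6E)-3-hydroxy-7-phenyl-2-[(1S,2E)-3-phenyl-1-{[2-(2-phenylethyl)-1,3-dioxolan-2-yl]methyl}prop-2-en-1-yl]hept-6-en-4-ynoate | C(Cc1ccccc1)C2(OCCO2)C[C@@H](/C=C/c3ccccc3)C(C(=O)OC(C)(C)C)C(O)C#C/C=C/c4ccccc4
F4 | step 12 | tert-butyl (6E)-5-(diethylamino)-3-oxo-7-phenyl-2-[(1S,2E)-3-phenyl-1-{[2-(2-phenylethyl)-1,3-dioxolan-2-yl]methyl}prop-2-en-1-yl]hepta-4,6-dienoate | C(Cc1ccccc1)C2(OCCO2)C[C@@H](/C=C/c3ccccc3)C(C(=O)OC(C)(C)C)C(=O)C=C(N(CC)CC)/C=C/c4ccccc4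
F5 | step 12 | tert-butyl (6E)-3,5-dioxo-2-[(1E,3S)-5-oxo-1,7-diphenylhept-1-en-3-yl]-7-phenylhept-6-enoate | O=C(CCc1ccccc1)C[C@@H](/C=C/c1ccccc1)C(C(=O)OC(C)(C)C)C(=O)CC(=O)/C=C/c1ccccc1
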